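The route rests on disconnecting the aryl ether bond O1–C8a of the pyranone ring (ring C). The key step closes ring C by copper-catalysed intramolecular O-arylation: the primary alkoxide of an acyclic 1,3-diol displaces bromine at C8a of ring A. It exploits the fact that C8a lies ortho to C4a, which carries the C4 carbon, and meta to both ring-A oxygens; C4 is kept as a carbinol, so that C3 is not enolisable under base and the secondary hydroxyl cannot compete (four-membered ring). The precursor, a (1R,2S)-1-(2-bromo-4,6-dibenzyloxyphenyl)-2-arylpropane-1,3-diol, comes from an Evans syn-aldol; Shi epoxidation, oxidation at C4 and hydrogenolysis complete the target.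

Key step: step 9

Remark: atoms are numbered as in isoflavanone (O1, C2, C3, C4, C4a, C5 to C8, C8a; ring B primed); ArA = 2,4-bis(benzyloxy)-6-bromophenyl, ArB = 3,4-bis(benzyloxy)-5-(3-methylbut-2-en-1-yl)phenyl; compounds 1, 3, 8 and 11 are taken as commercially available.

Step 1
Reactants: 1 3-bromo-4,5-dihydroxybenzaldehyde
Product: 2 3,4-bis(benzyloxy)-5-bromobenzaldehyde
Conditions: BnBr (2.4 equiv), K2CO3, DMF, 60 °C
Reagents that add atoms: benzyl bromide BrCc1ccccc1
Why: Williamson ether synthesis, in which both catechol phenoxides are alkylated while the non-enolisable aldehyde is inert to carbonate.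

Step 2
Reactants: 2 3,4-bis(benzyloxy)-5-bromobenzaldehyde; 3 tributyl(3-methylbut-2-en-1-yl)stannane
Product: 4 3,4-bis(benzyloxy)-5-(3-methylbut-2-en-1-yl)benzaldehyde
Conditions: Pd(PPh3)4 (5 mol %), DMF, 100 °C
Reagents that add atoms: none
Why: Stille coupling, in which zerovalent palladium inserts into the C–Br bond and the aryl(allyl)palladium formed after transmetalation should reductively eliminate at the unsubstituted allyl terminus to give the linear prenyl arene, the aldehyde being tolerated.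

Step 3
Reactants: 4 3,4-bis(benzyloxy)-5-(3-methylbut-2-en-1-yl)benzaldehyde
Product: 6 2-[3,4-bis(benzyloxy)-5-(3-methylbut-2-en-1-yl)phenyl]acetonitrile, via N-(1-tosylalkenyl)formamide 5 (not isolated)
Conditions: TosMIC, KOt-Bu, DME, −50 °C; then MeOH, reflux
Reagents that add atoms: tosylmethyl isocyanide (TosMIC) Cc1ccc(S(=O)(=O)C[N+]#[C-])cc1
Why: Van Leusen reductive cyanation, in which the TosMIC anion adds to the aldehyde to give formamide 5, whose methanolysis expels methyl formate and sulfinate and leaves the one-carbon-homologated nitrile.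

Step 4
Reactants: 6 2-[3,4-bis(benzyloxy)-5-(3-methylbut-2-en-1-yl)phenyl]acetonitrile
Product: 7 2-[3,4-bis(benzyloxy)-5-(3-methylbut-2-en-1-yl)phenyl]acetic acid
Conditions: KOH, EtOH/H2O, reflux; then 1 M HCl, 0 °C
Reagents that add atoms: potassium hydroxide [K+].[OH-]; water O
Why: Alkaline nitrile hydrolysis of an arylacetonitrile, to which benzyl ethers and the isolated trisubstituted alkene are stable.

Step 5
Reactants: 7 2-[3,4-bis(benzyloxy)-5-(3-methylbut-2-en-1-yl)phenyl]acetic acid; 8 (R)-4-benzyl-1,3-oxazolidin-2-one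
Product: 10 (4R)-4-benzyl-3-{2-[3,4-bis(benzyloxy)-5-(3-methylbut-2-en-1-yl)phenyl]acetyl}-1,3-oxazolidin-2-one, via mixed pivalic anhydride 9 (not isolated)
Conditions: PivCl, Et3N, THF, −20 °C; then LiCl, 8, −20 °C → rt
Reagents that add atoms: pivaloyl chloride CC(C)(C)C(Cl)=O (its atoms stay only in 9)
Why: N-acylation of the oxazolidinone through the mixed anhydride with LiCl assistance, a standard preparation of Evans imides from arylacetic acids.

Step 6
Reactants: 11 1,3-bis(benzyloxy)-5-bromobenzene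
Product: 13 2,4-bis(benzyloxy)-6-bromobenzaldehyde, via aryl iminium chloride 12 (not isolated)
Conditions: POCl3, DMF, 0 → 80 °C; then aq. NaOAc
Reagents that add atoms: N,N-dimethylformamide CN(C)C=O; phosphoryl chloride O=P(Cl)(Cl)Cl (chloride of 12); water O
Why: Vilsmeier–Haack formylation, in which the chloroiminium ion should attack the carbon next to bromine (para to one benzyloxy group, ortho to the other), which is less hindered than the site between the two benzyloxy groups.

Step 7
Reactants: 10 (4R)-4-benzyl-3-(ArB-acetyl)-1,3-oxazolidin-2-one; 13 2,4-bis(benzyloxy)-6-bromobenzaldehyde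
Product: 16 (4R)-4-benzyl-3-[(2R,3R)-3-ArA-2-ArB-3-hydroxypropanoyl]-1,3-oxazolidin-2-one, via boron enolate 14 (not isolated), via boron aldolate 15 (not isolated)
Conditions: Bu2BOTf, i-Pr2NEt, CH2Cl2, −78 → 0 °C; 13, −78 → 0 °C; then pH 7 buffer, MeOH, 30% H2O2, 0 °C
Reagents that add atoms: dibutylboron triflate CCCCB(CCCC)OS(=O)(=O)C(F)(F)F (its atoms stay only in 14 and 15)
Why: Evans boron syn-aldol, in which the Z-enolate reacts through a chair Zimmerman–Traxler transition state on the face opposite the auxiliary benzyl group, setting C2 (the future C3, R here) and the C3 carbinol (R, later erased) together.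

Step 8
Reactants: 16 (4R)-4-benzyl-3-[(2R,3R)-3-ArA-2-ArB-3-hydroxypropanoyl]-1,3-oxazolidin-2-one
Product: 17 (1R,2S)-1-[2,4-bis(benzyloxy)-6-bromophenyl]-2-[3,4-bis(benzyloxy)-5-(3-methylbut-2-en-1-yl)phenyl]propane-1,3-diol
Conditions: LiBH4, MeOH (1 equiv), THF, 0 °C
Reagents that add atoms: none
Why: Reductive cleavage of the imide by borohydride gives the primary alcohol without touching the aryl bromide or alkene, the aryl-bearing centre being unchanged in space and becoming S only through the change of CIP priorities.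

Step 9
Reactants: 17 (1R,2S)-1-ArA-2-ArB-propane-1,3-diol
Product: 18 (3S,4R)-5,7-bis(benzyloxy)-3-[3,4-bis(benzyloxy)-5-(3-methylbut-2-en-1-yl)phenyl]-3,4-dihydro-2H-chromen-4-ol (3,4-trans)
Conditions: CuI (10 mol %), 3,4,7,8-tetramethyl-1,10-phenanthroline (20 mol %), Cs2CO3 (2 equiv), toluene, 90 °C
Reagents that add atoms: none
Why: Cs2CO3 deprotonates the primary hydroxyl, the monovalent copper–phenanthroline alkoxide adds oxidatively into the C8a–Br bond to give an aryl trivalent-copper alkoxide held in a seven-membered chelate, and C–O reductive elimination forms O1–C8a and returns monovalent copper. The closest known reaction type is the Ullmann-type copper-catalysed intramolecular O-arylation of aliphatic alcohols with aryl bromides, which is established for chroman rings. Ring C closes in a 6-exo-trig sense at the aromatic carbon C8a, the C–Br bond being exocyclic to the new ring. No stereocentre is formed; C3 (S) and C4 (R) come unchanged from the aldol, and C3 cannot epimerise under carbonate because C4 is still a carbinol and not a ketone. The selectivity needed is primary over secondary hydroxyl and C–O coupling over loss of bromine: the secondary C4–OH could only close a four-membered ring, copper alkoxides do not suffer the β-hydride elimination that a chelated palladium alkoxide would, C8a–Br is the only aryl halide, and it lies meta to both benzyloxy groups so that no ortho or para donor retards oxidative addition.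

Step 10
Reactants: 18 (3S,4R)-5,7-bis(benzyloxy)-3-ArB-chroman-4-ol
Product: 19 (3S,4R)-5,7-bis(benzyloxy)-3-[3,4-bis(benzyloxy)-5-{[(2R)-3,3-dimethyloxiran-2-yl]methyl}phenyl]-3,4-dihydro-2H-chromen-4-ol
Conditions: 1,2:4,5-di-O-isopropylidene-β-D-erythro-2,3-hexodiulo-2,6-pyranose (D-fructose-derived Shi ketone, 30 mol %), KHSO5 (as 2KHSO5·KHSO4·K2SO4), K2CO3, Bu4NHSO4, MeCN/CH2(OMe)2–aq. Na2B4O7 buffer (pH 10.5), 0 °C
Reagents that add atoms: potassium peroxymonosulfate [K+].[O-]S(=O)(=O)OO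
Why: Shi epoxidation, in which the chiral dioxirane transfers oxygen to the trisubstituted alkene through a spiro transition state and reagent control should give the (R)-epoxide as for other 2-methylalk-2-enes, while the basic buffer spares the acid-labile benzylic alcohol and no enolisable centre is present yet.

Step 11
Reactants: 19 (3S,4R)-epoxy chromanol
Product: 20 (3S)-5,7-bis(benzyloxy)-3-[3,4-bis(benzyloxy)-5-{[(2R)-3,3-dimethyloxiran-2-yl]methyl}phenyl]-2,3-dihydro-4H-chromen-4-one
Conditions: Dess–Martin periodinane, NaHCO3, CH2Cl2, 0 °C → rt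
Reagents that add atoms: none
Why: Dess–Martin oxidation of the secondary benzylic alcohol under bicarbonate buffer gives the ketone without acid or strong base, so the now enolisable C3 centre and the epoxide should be preserved.

Step 12
Reactants: 20 (3S)-tetrabenzyl epoxy isoflavanone
Product: 21 (3S)-3-[3,4-dihydroxy-5-{[(2R)-3,3-dimethyloxiran-2-yl]methyl}phenyl]-5,7-dihydroxy-2,3-dihydro-4H-chromen-4-one (target)
Conditions: H2 (1 atm), 10% Pd/C, EtOAc, rt
Reagents that add atoms: none
Why: Hydrogenolysis of the four aryl benzyl ethers in a neutral aprotic solvent, where the non-benzylic trialkyl epoxide and the electron-rich aryl ketone are reduced far more slowly and no acid or base is present to epimerise C3.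

Compound list

1 | 3-bromo-4,5-dihydroxybenzaldehyde | O=Cc1cc(O)c(O)c(Br)c1 | starting material
2 | 3,4-bis(benzyloxy)-5-bromobenzaldehyde | O=Cc1cc(OCc2ccccc2)c(OCc2ccccc2)c(Br)c1 | intermediate
3 | tributyl(3-methylbut-2-en-1-yl)stannane | CC(C)=CC[Sn](CCCC)(CCCC)CCCC | starting material
4 | 3,4-bis(benzyloxy)-5-(3-methylbut-2-en-1-yl)benzaldehyde | O=Cc1cc(OCc2ccccc2)c(OCc2ccccc2)c(CC=C(C)C)c1 | intermediate
5 | N-{2-ArB-1-[(4-methylphenyl)sulfonyl]ethenyl}formamide (potassium salt in the flask; alkene geometry immaterial) | O=CNC(=Cc1cc(OCc2ccccc2)c(OCc2ccccc2)c(CC=C(C)C)c1)S(=O)(=O)c1ccc(C)cc1 | intermediate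
6 | 2-[3,4-bis(benzyloxy)-5-(3-methylbut-2-en-1-yl)phenyl]acetonitrile | N#CCc1cc(OCc2ccccc2)c(OCc2ccccc2)c(CC=C(C)C)c1 | intermediate
7 | 2-[3,4-bis(benzyloxy)-5-(3-methylbut-2-en-1-yl)phenyl]acetic acid | OC(=O)Cc1cc(OCc2ccccc2)c(OCc2ccccc2)c(CC=C(C)C)c1 | intermediate
8 | (R)-4-benzyl-1,3-oxazolidin-2-one | O=C1N[C@H](Cc2ccccc2)CO1 | starting material
9 | mixed anhydride of 7 with pivalic acid | CC(C)(C)C(=O)OC(=O)Cc1cc(OCc2ccccc2)c(OCc2ccccc2)c(CC=C(C)C)c1 | intermediate
10 | (4R)-4-benzyl-3-{2-[3,4-bis(benzyloxy)-5-(3-methylbut-2-en-1-yl)phenyl]acetyl}-1,3-oxazolidin-2-one | O=C(Cc1cc(OCc2ccccc2)c(OCc2ccccc2)c(CC=C(C)C)c1)N1C(=O)OC[C@H]1Cc1ccccc1 | intermediate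
11 | 1,3-bis(benzyloxy)-5-bromobenzene | Brc1cc(OCc2ccccc2)cc(OCc2ccccc2)c1 | starting material
12 | N-[2,4-bis(benzyloxy)-6-bromobenzylidene]-N-methylmethanaminium chloride | C[N+](C)=Cc1c(Br)cc(OCc2ccccc2)cc1OCc1ccccc1.[Cl-] | intermediate
13 | 2,4-bis(benzyloxy)-6-bromobenzaldehyde | O=Cc1c(Br)cc(OCc2ccccc2)cc1OCc1ccccc1 | intermediate
14 | dibutylboron (Z)-enolate of 10, (4R)-4-benzyl-3-{(1Z)-2-ArB-1-[(dibutylboranyl)oxy]ethenyl}-1,3-oxazolidin-2-one | CCCCB(CCCC)O/C(N1C(=O)OC[C@H]1Cc1ccccc1)=C\c1cc(OCc2ccccc2)c(OCc2ccccc2)c(CC=C(C)C)c1 | intermediate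
15 | O-dibutylboranyl derivative (boron aldolate) of 16 | O=C([C@H](c1cc(CC=C(C)C)c(OCc2ccccc2)c(OCc2ccccc2)c1)[C@@H](OB(CCCC)CCCC)c1c(Br)cc(OCc2ccccc2)cc1OCc1ccccc1)N1C(=O)OC[C@H]1Cc1ccccc1 | intermediate
16 | (4R)-4-benzyl-3-[(2R,3R)-3-[2,4-bis(benzyloxy)-6-bromophenyl]-2-[3,4-bis(benzyloxy)-5-(3-methylbut-2-en-1-yl)phenyl]-3-hydroxypropanoyl]-1,3-oxazolidin-2-one | O=C([C@H](c1cc(CC=C(C)C)c(OCc2ccccc2)c(OCc2ccccc2)c1)[C@@H](O)c1c(Br)cc(OCc2ccccc2)cc1OCc1ccccc1)N1C(=O)OC[C@H]1Cc1ccccc1 | intermediate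
17 | (1R,2S)-1-[2,4-bis(benzyloxy)-6-bromophenyl]-2-[3,4-bis(benzyloxy)-5-(3-methylbut-2-en-1-yl)phenyl]propane-1,3-diol | OC[C@H](c1cc(CC=C(C)C)c(OCc2ccccc2)c(OCc2ccccc2)c1)[C@@H](O)c1c(Br)cc(OCc2ccccc2)cc1OCc1ccccc1 | intermediate
18 | (3S,4R)-5,7-bis(benzyloxy)-3-[3,4-bis(benzyloxy)-5-(3-methylbut-2-en-1-yl)phenyl]-3,4-dihydro-2H-chromen-4-ol | CC(C)=CCc1cc([C@H]2COc3cc(OCc4ccccc4)cc(OCc4ccccc4)c3[C@@H]2O)cc(OCc2ccccc2)c1OCc1ccccc1 | intermediate
19 | (3S,4R)-5,7-bis(benzyloxy)-3-[3,4-bis(benzyloxy)-5-{[(2R)-3,3-dimethyloxiran-2-yl]methyl}phenyl]-3,4-dihydro-2H-chromen-4-ol | CC1(C)O[C@@H]1Cc1cc([C@H]2COc3cc(OCc4ccccc4)cc(OCc4ccccc4)c3[C@@H]2O)cc(OCc2ccccc2)c1OCc1ccccc1 | intermediate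
20 | (3S)-5,7-bis(benzyloxy)-3-[3,4-bis(benzyloxy)-5-{[(2R)-3,3-dimethyloxiran-2-yl]methyl}phenyl]-2,3-dihydro-4H-chromen-4-one | CC1(C)O[C@@H]1Cc1cc([C@H]2COc3cc(OCc4ccccc4)cc(OCc4ccccc4)c3C2=O)cc(OCc2ccccc2)c1OCc1ccccc1 | intermediate
21 | (3S)-3-[3,4-dihydroxy-5-{[(2R)-3,3-dimethyloxiran-2-yl]methyl}phenyl]-5,7-dihydroxy-2,3-dihydro-4H-chromen-4-one | CC1(C)O[C@@H]1Cc1cc([C@H]2COc3cc(O)cc(O)c3C2=O)cc(O)c1O | target

Total step count: 12. Longest linear sequence: 11 steps (steps 1 to 5, then 7 to 12, from compound 1).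

Steps most likely to fail

Step 7. The boron enolate may add slowly and reversibly to the di-ortho-substituted, electron-rich aldehyde, so that conversion stalls and retro-aldol during work-up erodes the diastereomeric purity. The fallback replaces the aldol by C-acylation and chelation-controlled reduction; it sets out from 7 and 13 and returns at 17. Acid 7 is converted as in step 5, through 9 but with commercial (S)-4-benzyl-1,3-oxazolidin-2-one, into the (4S)-imide F1. Aldehyde 13 is oxidised (NaClO2, NaH2PO4, 2-methylbut-2-ene, t-BuOH/H2O) to 2,4-bis(benzyloxy)-6-bromobenzoic acid F2, which oxalyl chloride with catalytic DMF converts into the acid chloride F3. The lithium enolate of F1 (LiN(i-Pr)2, THF, −78 °C) is acylated with F3 under chelate control, on the enolate face opposite to that used by the boron aldol (hence the enantiomeric auxiliary), to give the (2R)-β-keto imide F4, which allylic strain should keep from enolising. Zn(BH4)2 (CH2Cl2/Et2O, −20 °C) should reduce F4 under chelation control to the syn-(2R,3R)-hydroxy imide F5, and LiBH4 as in step 8 then gives diol 17.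

Step 12. Once the C4′ benzyl ether is cleaved, the free phenol may open the neighbouring epoxide by five-membered ring closure on the catalyst surface, and over-reduction of the epoxide may compete. The fallback removes the benzyl groups before the epoxide exists and ends with fluoride; it sets out from 18 and returns at 21. Alcohol 18 is oxidised (Dess–Martin periodinane, NaHCO3, CH2Cl2) to the tetrabenzyl prenyl isoflavanone F6. Debenzylation without hydrogen (BCl3, pentamethylbenzene, CH2Cl2, −78 °C) gives the tetraphenol F7. Silylation (TBSCl, imidazole, DMF, 0 °C; the hydrogen-bonded 5-OH stays free) gives the tris-silyl ether F8. Shi epoxidation with the ketone of step 10, used stoichiometrically near pH 8 (NaHCO3) to spare C3, gives the epoxide F9. Bu4NF buffered with AcOH (THF, 0 °C) then liberates 21.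

Step 9. Oxidative addition at the ortho-substituted bromide may be sluggish, so that protodebromination or decomposition of the dialkoxide at 90 °C outruns ring closure. The fallback forms the same O1–C8a bond without a metal catalyst, through an aryne; it sets out from 17 and returns at 18. Diol 17 is treated with LiN(i-Pr)2 (4 equiv, THF, −78 → 0 °C). After the dialkoxide has formed, C8–H, the only hydrogen ortho to bromine and flanked by the C7 benzyloxy group, is removed and LiBr is lost to give the aryne F10 (not isolated), with the triple bond between C8 and C8a. The tethered primary alkoxide adds at C8a, which is the only aryne carbon it can reach through a six-membered ring and also the carbon remote from the C7 benzyloxy group, so that the aryl anion develops at C8 next to that inductively withdrawing oxygen. Protonation at C8 gives 18.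

Further compounds

F1 | step 7 | (4S)-4-benzyl-3-{2-[3,4-bis(benzyloxy)-5-(3-methylbut-2-en-1-yl)phenyl]acetyl}-1,3-oxazolidin-2-one | O=C(Cc1cc(OCc2ccccc2)c(OCc2ccccc2)c(CC=C(C)C)c1)N1C(=O)OC[C@@H]1Cc1ccccc1
F2 | step 7 | 2,4-bis(benzyloxy)-6-bromobenzoic acid | OC(=O)c1c(Br)cc(OCc2ccccc2)cc1OCc1ccccc1
F3 | step 7 | 2,4-bis(benzyloxy)-6-bromobenzoyl chloride | O=C(Cl)c1c(Br)cc(OCc2ccccc2)cc1OCc1ccccc1
F4 | step 7 | (4S)-4-benzyl-3-[(2R)-3-[2,4-bis(benzyloxy)-6-bromophenyl]-2-[3,4-bis(benzyloxy)-5-(3-methylbut-2-en-1-yl)phenyl]-3-oxopropanoyl]-1,3-oxazolidin-2-one | O=C([C@H](c1cc(CC=C(C)C)c(OCc2ccccc2)c(OCc2ccccc2)c1)C(=O)c1c(Br)cc(OCc2ccccc2)cc1OCc1ccccc1)N1C(=O)OC[C@@H]1Cc1ccccc1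
F5 | step 7 | (4S)-4-benzyl-3-[(2R,3R)-3-[2,4-bis(benzyloxy)-6-bromophenyl]-2-[3,4-bis(benzyloxy)-5-(3-methylbut-2-en-1-yl)phenyl]-3-hydroxypropanoyl]-1,3-oxazolidin-2-one | O=C([C@H](c1cc(CC=C(C)C)c(OCc2ccccc2)c(OCc2ccccc2)c1)[C@@H](O)c1c(Br)cc(OCc2ccccc2)cc1OCc1ccccc1)N1C(=O)OC[C@@H]1Cc1ccccc1
F6 | step 12 | (3S)-5,7-bis(benzyloxy)-3-[3,4-bis(benzyloxy)-5-(3-methylbut-2-en-1-yl)phenyl]-2,3-dihydro-4H-chromen-4-one | CC(C)=CCc1cc([C@H]2COc3cc(OCc4ccccc4)cc(OCc4ccccc4)c3C2=O)cc(OCc2ccccc2)c1OCc1ccccc1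
F7 | step 12 | (3S)-3-[3,4-dihydroxy-5-(3-methylbut-2-en-1-yl)phenyl]-5,7-dihydroxy-2,3-dihydro-4H-chromen-4-one | CC(C)=CCc1cc([C@H]2COc3cc(O)cc(O)c3C2=O)cc(O)c1O
F8 | step 12 | (3S)-7-(tert-butyldimethylsilyloxy)-3-[3,4-bis(tert-butyldimethylsilyloxy)-5-(3-methylbut-2-en-1-yl)phenyl]-5-hydroxy-2,3-dihydro-4H-chromen-4-one | CC(C)=CCc1cc([C@H]2COc3cc(O[Si](C)(C)C(C)(C)C)cc(O)c3C2=O)cc(O[Si](C)(C)C(C)(C)C)c1O[Si](C)(C)C(C)(C)C
F9 | step 12 | (3S)-7-(tert-butyldimethylsilyloxy)-3-[3,4-bis(tert-butyldimethylsilyloxy)-5-{[(2R)-3,3-dimethyloxiran-2-yl]methyl}phenyl]-5-hydroxy-2,3-dihydro-4H-chromen-4-one | CC1(C)O[C@@H]1Cc1cc([C@H]2COc3cc(O[Si](C)(C)C(C)(C)C)cc(O)c3C2=O)cc(O[Si](C)(C)C(C)(C)C)c1O[Si](C)(C)C(C)(C)C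
F10 | step 9 | (1R,2S)-1-[2,4-bis(benzyloxy)-5,6-didehydrophenyl]-2-ArB-propane-1,3-diol (aryne, present as its dilithium alkoxide) | OC[C@H](c1cc(CC=C(C)C)c(OCc2ccccc2)c(OCc2ccccc2)c1)[C@@H](O)C1=C(OCc2ccccc2)C=C(OCc2ccccc2)C#C1
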